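**Retrosynthetic overview**

1. Locants of the spiroketal: O1, C2 (methyl), C3, C4, C5 (spiro), O6, C7 (hexyl), C8, C9; ring B = O1–C2–C3–C4–C5, ring A = C5–O6–C7–C8–C9. Ring B is opened last at O1–C5: a catalyst-controlled addition of the C2 hydroxyl to C5 of a 2,3-dihydrofuran (ring A with C5=C9) closes the last ring and sets C5, the one stereocentre with no intrinsic bias.
2. Enabling feature: C5 is the ketal carbon shared by rings A and B and has a ring CH2 (C9) in ring A, so it can be stored as the enol ether carbon O6–C5=C9; O1 on C2 sits three carbons away (C2–C3–C4–C5), set up for a 5-exo closure.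
3. Ring A: 5-endo-dig cycloisomerisation of a C7-hydroxy C9≡C5 alkyne. The propyne unit C4–C5≡C9 acts as a double nucleophile that joins two electrophilic epoxide carbons (C3 of (S)-2-methyloxirane, C8 of an (S)-oxirane), which answers both 1,4-dioxygen relationships around C5.
4. Lactone ring: aryl ketone from 3,5-dimethoxybenzonitrile, asymmetric transfer hydrogenation (lactone C3), ortho-bromination, bromine–lithium exchange/CO2/lactonisation; C7 from a hydrolytic kinetic resolution.
5. Ring order: arene (purchased), lactone ring (step 10), ring A (step 11), ring B (step 13).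

Key step: step 13

Remark: the (5R) and (5S) spiro epimers of this 2,7-disubstituted 1,6-dioxaspiro[4.4]nonane are taken to be close in energy, so C5 is set under kinetic catalyst control and not by equilibration.

**Route**

Step 1
Reactants: 1 8-bromooct-1-ene; 2 3,5-dimethoxybenzonitrile
Product: 5 1-(3,5-dimethoxyphenyl)non-8-en-1-one, via oct-7-enylmagnesium bromide 3 (not isolated), via N-bromomagnesio ketimine 4 (not isolated)
Conditions: 1, Mg, THF, reflux; then 2, CuBr (2 mol%), THF, reflux; then 2 M HCl, rt
Reagents that add atoms: water (O)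
Why: Grignard addition to a nitrile stops at the N-magnesio ketimine, which cannot take up a second equivalent, and acidic hydrolysis should give the aryl ketone; no stereocentre is formed.

Step 2
Reactants: 5 1-(3,5-dimethoxyphenyl)non-8-en-1-one
Product: 6 (1R)-1-(3,5-dimethoxyphenyl)non-8-en-1-ol
Conditions: RuCl[(R,R)-TsDPEN](p-cymene) (1 mol%), HCO2H/Et3N (5:2), 30 °C
Reagents that add atoms: none
Why: Noyori–Ikariya asymmetric transfer hydrogenation of an aryl alkyl ketone, in which the CH/π contact between the aryl ring and the arene ligand in the six-membered hydride-transfer transition state should give the (R)-carbinol with the (R,R)-catalyst, the isolated alkene being inert to the ruthenium hydride.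

Step 3
Reactants: 6 (1R)-1-(3,5-dimethoxyphenyl)non-8-en-1-ol
Product: 7 (1R)-1-(2-bromo-3,5-dimethoxyphenyl)non-8-en-1-ol
Conditions: NBS (1.05 equiv), CH2Cl2, −20 → 0 °C, dark
Reagents that add atoms: N-bromosuccinimide (O=C1CCC(=O)N1Br)
Why: Electrophilic aromatic bromination should occur at C2 (equivalent to C6), ortho to one methoxy group and para to the other, rather than at C4 between both methoxy groups, and the doubly activated arene should react faster than the isolated terminal alkene in an aprotic solvent at low temperature.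

Step 4
Reactants: 7 (1R)-1-(2-bromo-3,5-dimethoxyphenyl)non-8-en-1-ol
Product: 8 (1R)-1-(2-bromo-3,5-dimethoxyphenyl)-7-(oxiran-2-yl)heptan-1-ol, both oxirane epimers
Conditions: mCPBA (1.2 equiv), CH2Cl2, 0 °C → rt
Reagents that add atoms: 3-chloroperoxybenzoic acid (OOC(=O)c1cccc(Cl)c1)
Why: Prilezhaev epoxidation of the terminal alkene; the remote benzylic stereocentre cannot bias the alkene faces, so both oxirane epimers are expected and the oxirane centre is set in step 5.

Step 5
Reactants: 8 (1R)-1-(2-bromo-3,5-dimethoxyphenyl)-7-(oxiran-2-yl)heptan-1-ol, both oxirane epimers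
Product: 9 (1R)-1-(2-bromo-3,5-dimethoxyphenyl)-7-[(2S)-oxiran-2-yl]heptan-1-ol
Conditions: (S,S)-(salen)Co(OAc) (1 mol%; salen = N,N'-bis(3,5-di-tert-butylsalicylidene)cyclohexane-1,2-diamine dianion), H2O (0.55 equiv), THF, 0 °C → rt
Reagents that add atoms: none
Why: Jacobsen hydrolytic kinetic resolution, in which the cooperative (salen)Co catalyst should hydrolyse the (R)-oxirane epimer to the triol and leave the (S)-oxirane epimer, the oxirane configuration being fixed by the catalyst and not by the distant carbinol.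

Step 6
Reactants: 10 1-(trimethylsilyl)prop-1-yne; 11 (S)-2-methyloxirane
Product: 13 (2S)-6-(trimethylsilyl)hex-5-yn-2-ol, via 3-lithio-1-(trimethylsilyl)prop-1-yne 12 (not isolated)
Conditions: 10, n-BuLi, TMEDA, THF, −78 → 0 °C; then 11, −78 °C → rt; then H2O
Reagents that add atoms: none
Why: Propargylic lithiation of the silylpropyne and SN2 opening of the epoxide at its unsubstituted carbon (the silyl group blocks the alkyne terminus and steers coupling to the propargylic carbon), so the carbinol stereocentre is carried over unchanged from (S)-2-methyloxirane.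

Step 7
Reactants: 13 (2S)-6-(trimethylsilyl)hex-5-yn-2-ol
Product: 14 tert-butyldimethyl{[(2S)-6-(trimethylsilyl)hex-5-yn-2-yl]oxy}silane
Conditions: TBSCl, imidazole, DMF, rt
Reagents that add atoms: tert-butyldimethylsilyl chloride (CC(C)(C)[Si](C)(C)Cl)
Why: Imidazole-promoted silylation of a secondary alcohol; the ether keeps this oxygen out of the alkyne cyclisation of step 11 so that ring A forms alone.

Step 8
Reactants: 14 tert-butyldimethyl{[(2S)-6-(trimethylsilyl)hex-5-yn-2-yl]oxy}silane
Product: 15 tert-butyl[(2S)-hex-5-yn-2-yloxy]dimethylsilane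
Conditions: K2CO3 (0.2 equiv), MeOH, rt
Reagents that add atoms: none
Why: Base-catalysed methanolysis of the alkynyl C–Si bond (protodesilylation), which should leave the more hindered O–Si bond intact.

Step 9
Reactants: 15 tert-butyl[(2S)-hex-5-yn-2-yloxy]dimethylsilane; 9 (1R)-1-(2-bromo-3,5-dimethoxyphenyl)-7-[(2S)-oxiran-2-yl]heptan-1-ol
Product: 17 (1R,8S,14S)-1-(2-bromo-3,5-dimethoxyphenyl)-14-[(tert-butyldimethylsilyl)oxy]pentadec-10-yne-1,8-diol, via lithium acetylide 16 (not isolated)
Conditions: 15 (3 equiv), n-BuLi (2.9 equiv), THF, −78 °C; BF3·OEt2 (3 equiv); then 9, −78 °C; then H2O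
Reagents that add atoms: none
Why: Yamaguchi–Hirao alkynylation, in which the BF3-activated oxirane should be opened by the acetylide at its CH2 carbon by SN2, so the C–O bond of the (S)-centre is not touched, while one equivalent of acetylide is spent on the free benzylic hydroxyl and the aryl bromide and silyl ether are inert at −78 °C.

Step 10
Reactants: 17 (1R,8S,14S)-1-(2-bromo-3,5-dimethoxyphenyl)-14-[(tert-butyldimethylsilyl)oxy]pentadec-10-yne-1,8-diol
Product: 20 (3R)-3-[(7S,13S)-13-[(tert-butyldimethylsilyl)oxy]-7-hydroxytetradec-9-yn-1-yl]-5,7-dimethoxy-2-benzofuran-1(3H)-one, via trilithiated aryl species 18 (not isolated), via hydroxy acid 19 (not isolated)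
Conditions: n-BuLi (3.3 equiv), THF, −78 °C; CO2, −78 °C → rt; then 1 M HCl, 0 °C → rt
Reagents that add atoms: carbon dioxide (O=C=O)
Why: After deprotonation of both hydroxyls, bromine–lithium exchange and carboxylation of the aryllithium should give the 2-(1-hydroxyalkyl)benzoic acid, which lactonises on acidification to the five-membered phthalide (the other hydroxyl is out of reach), with no bond to a stereocentre broken.

Step 11
Reactants: 20 (3R)-3-[(7S,13S)-13-[(tert-butyldimethylsilyl)oxy]-7-hydroxytetradec-9-yn-1-yl]-5,7-dimethoxy-2-benzofuran-1(3H)-one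
Product: 21 (3R)-3-{6-[(2S)-5-{(3S)-3-[(tert-butyldimethylsilyl)oxy]butyl}-2,3-dihydrofuran-2-yl]hexyl}-5,7-dimethoxy-2-benzofuran-1(3H)-one
Conditions: PdCl2(PhCN)2 (5 mol%), anhydrous Et2O, rt; then Et3N, basic alumina
Reagents that add atoms: none
Why: Palladium dichloride-catalysed cycloisomerisation of a 3-alkyn-1-ol, in which the π-activated alkyne is attacked by the C7 hydroxyl at the distal carbon C5 (5-endo-dig, the 4-exo alternative being strained) and protodepalladation should release the 2,3-dihydrofuran; C7 keeps its configuration because its C–O bond is not broken.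

Step 12
Reactants: 21 (3R)-3-{6-[(2S)-5-{(3S)-3-[(tert-butyldimethylsilyl)oxy]butyl}-2,3-dihydrofuran-2-yl]hexyl}-5,7-dimethoxy-2-benzofuran-1(3H)-one
Product: 22 (3R)-3-{6-[(2S)-5-[(3S)-3-hydroxybutyl]-2,3-dihydrofuran-2-yl]hexyl}-5,7-dimethoxy-2-benzofuran-1(3H)-one
Conditions: TBAF, THF, 0 °C → rt; aqueous NaHCO3 work-up, Et3N-treated silica
Reagents that add atoms: none
Why: Fluoride-mediated cleavage of the silyl ether under basic conditions, which should leave the acid-labile enol ether and the lactone untouched and free the C2 hydroxyl only at this point.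

Step 13
Reactants: 22 (3R)-3-{6-[(2S)-5-[(3S)-3-hydroxybutyl]-2,3-dihydrofuran-2-yl]hexyl}-5,7-dimethoxy-2-benzofuran-1(3H)-one
Product: 23 (3R)-5,7-dimethoxy-3-{6-[(2S,5R,7S)-7-methyl-1,6-dioxaspiro[4.4]nonan-2-yl]hexyl}-2-benzofuran-1(3H)-one (target)
Conditions: enantiopure imidodiphosphoric acid built from two 3,3'-bis(2,4,6-triethylphenyl)-1,1'-bi-2-naphthol units (5 mol%), MTBE, 4 Å MS, −35 °C
Reagents that add atoms: none
Why: The acid protonates the enol ether at C9 while its phosphoryl oxygen holds the C2 hydroxyl, so O1 adds to C5 of the developing O6=C5 oxocarbenium inside the chiral ion pair (an asynchronous addition of O–H across C5=C9). The closest known reaction type is the confined Brønsted acid-catalysed asymmetric spiroacetalisation of hydroxy-tethered cyclic enol ethers, which covers dihydrofurans and the catalyst-controlled formation of either spiro epimer from a chiral substrate. Ring B closes 5-exo-trig, O1 attacking C5 with the C5=O6 bond outside the new ring. C5 is the only new stereocentre and is controlled by the catalyst, which shields one face of C5 in its confined pocket; C2 and C7 are preset and not touched, and the catalyst antipode that delivers (5R) is to be fixed in a trial with each enantiomer. The step needs kinetic control, because the (5R) and (5S) ketals are expected to be close in energy; the weak, bulky acid at −35 °C should protonate only the enol ether, the one basic π bond of 22, and should not reionise the product ketal, while the hydroxyl three carbons away from C5 allows no closure other than to the five-membered ring.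

**Compound list**

1 | 8-bromooct-1-ene | BrCCCCCCC=C | starting material
2 | 3,5-dimethoxybenzonitrile | COc1cc(OC)cc(c1)C#N | starting material
3 | oct-7-enylmagnesium bromide | C=CCCCCCC[Mg]Br | intermediate
4 | N-bromomagnesio ketimine of 1-(3,5-dimethoxyphenyl)non-8-en-1-one | COc1cc(OC)cc(c1)C(CCCCCCC=C)=N[Mg]Br | intermediate
5 | 1-(3,5-dimethoxyphenyl)non-8-en-1-one | COc1cc(OC)cc(c1)C(=O)CCCCCCC=C | intermediate
6 | (1R)-1-(3,5-dimethoxyphenyl)non-8-en-1-ol | COc1cc(OC)cc(c1)[C@@H](CCCCCCC=C)O | intermediate
7 | (1R)-1-(2-bromo-3,5-dimethoxyphenyl)non-8-en-1-ol | COc1cc(OC)c(Br)c(c1)[C@@H](CCCCCCC=C)O | intermediate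
8 | (1R)-1-(2-bromo-3,5-dimethoxyphenyl)-7-(oxiran-2-yl)heptan-1-ol, both oxirane epimers | COc1cc(OC)c(Br)c(c1)[C@@H](CCCCCCC2CO2)O | intermediate
9 | (1R)-1-(2-bromo-3,5-dimethoxyphenyl)-7-[(2S)-oxiran-2-yl]heptan-1-ol | COc1cc(OC)c(Br)c(c1)[C@@H](CCCCCC[C@H]2CO2)O | intermediate
10 | 1-(trimethylsilyl)prop-1-yne | CC#C[Si](C)(C)C | starting material
11 | (S)-2-methyloxirane | C[C@H]1CO1 | starting material
12 | 3-lithio-1-(trimethylsilyl)prop-1-yne | [Li]CC#C[Si](C)(C)C | intermediate
13 | (2S)-6-(trimethylsilyl)hex-5-yn-2-ol | C[Si](C)(C)C#CCC[C@H](C)O | intermediate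
14 | tert-butyldimethyl{[(2S)-6-(trimethylsilyl)hex-5-yn-2-yl]oxy}silane | C[Si](C)(C)C#CCC[C@H](C)O[Si](C)(C)C(C)(C)C | intermediate
15 | tert-butyl[(2S)-hex-5-yn-2-yloxy]dimethylsilane | C#CCC[C@H](C)O[Si](C)(C)C(C)(C)C | intermediate
16 | lithium acetylide of 15 | [Li]C#CCC[C@H](C)O[Si](C)(C)C(C)(C)C | intermediate
17 | (1R,8S,14S)-1-(2-bromo-3,5-dimethoxyphenyl)-14-[(tert-butyldimethylsilyl)oxy]pentadec-10-yne-1,8-diol | COc1cc(OC)c(Br)c(c1)[C@@H](CCCCCC[C@H](O)CC#CCC[C@H](C)O[Si](C)(C)C(C)(C)C)O | intermediate
18 | trilithiated aryl species (aryllithium, two lithium alkoxides) from 17 | COc1cc(OC)c([Li])c(c1)[C@@H](CCCCCC[C@H](O[Li])CC#CCC[C@H](C)O[Si](C)(C)C(C)(C)C)O[Li] | intermediate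
19 | 2-[(1R,8S,14S)-14-[(tert-butyldimethylsilyl)oxy]-1,8-dihydroxypentadec-10-yn-1-yl]-4,6-dimethoxybenzoic acid | COc1cc(OC)c(C(=O)O)c(c1)[C@@H](CCCCCC[C@H](O)CC#CCC[C@H](C)O[Si](C)(C)C(C)(C)C)O | intermediate
20 | (3R)-3-[(7S,13S)-13-[(tert-butyldimethylsilyl)oxy]-7-hydroxytetradec-9-yn-1-yl]-5,7-dimethoxy-2-benzofuran-1(3H)-one | COc1cc(OC)c2c(c1)[C@@H](CCCCCC[C@H](O)CC#CCC[C@H](C)O[Si](C)(C)C(C)(C)C)OC2=O | intermediate
21 | (3R)-3-{6-[(2S)-5-{(3S)-3-[(tert-butyldimethylsilyl)oxy]butyl}-2,3-dihydrofuran-2-yl]hexyl}-5,7-dimethoxy-2-benzofuran-1(3H)-one | COc1cc(OC)c2c(c1)[C@@H](CCCCCC[C@H]1CC=C(CC[C@H](C)O[Si](C)(C)C(C)(C)C)O1)OC2=O | intermediate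
22 | (3R)-3-{6-[(2S)-5-[(3S)-3-hydroxybutyl]-2,3-dihydrofuran-2-yl]hexyl}-5,7-dimethoxy-2-benzofuran-1(3H)-one | COc1cc(OC)c2c(c1)[C@@H](CCCCCC[C@H]1CC=C(CC[C@H](C)O)O1)OC2=O | intermediate
23 | (3R)-5,7-dimethoxy-3-{6-[(2S,5R,7S)-7-methyl-1,6-dioxaspiro[4.4]nonan-2-yl]hexyl}-2-benzofuran-1(3H)-one | COc1cc(OC)c2c(c1)[C@@H](CCCCCC[C@H]1CC[C@@]3(CC[C@H](C)O3)O1)OC2=O | target

**Step count and risks**

Total step count: 13. Longest linear sequence: 10 steps (steps 1 to 5 and 9 to 13).

Risk 1, step 13. The catalyst control may be insufficient: a mismatched pairing with the preset C2 and C7 centres, a poor fit of the long C7 chain in the confined pocket, or reionisation of the product ketal would erode the selectivity at C5. The fallback gives up kinetic control and uses equilibration with recycling. It sets out from 22, which is treated with pyridinium p-toluenesulfonate in CH2Cl2 at rt to give 23 together with its (5S)-spiro epimer F1. The two are separated by chromatography, F1 is returned to the same acid to re-equilibrate, and the material is recycled. The fallback comes back to the route at 23.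

Risk 2, step 11. The cycloisomerisation may not stop at the enol ether: unreacted alcohol can add to the enol ether product (oligomeric mixed ketals), or adventitious water can hydrate it. The fallback traps ring A as an isolable ketal and never handles a free enol ether. It sets out from 20, which with Ph3PAuCl/AgOTf (2 mol%) in MeOH/CH2Cl2 at rt should undergo tandem 5-endo cycloisomerisation and methanol addition to the methyl ketal F2 (both C5 anomers). TBAF in THF then gives the hydroxy methyl ketal F3. The same chiral imidodiphosphoric acid (of the enantiomeric series that gives the (5R) ketal; 5 Å MS, MTBE, −35 °C) should close ring B by intramolecular transketalisation with loss of methanol. The fallback comes back to the route at 23.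

Risk 3, step 3. Bromination of the terminal alkene or oxidation of the benzylic alcohol may compete with the ring bromination. The fallback brings the bromine in with the arene. It sets out from the Grignard reagent 3, which is added to purchased 2-bromo-3,5-dimethoxybenzaldehyde (COc1cc(OC)c(Br)c(C=O)c1) to give racemic 1-(2-bromo-3,5-dimethoxyphenyl)non-8-en-1-ol F4. Oxidation with MnO2 in CH2Cl2 gives 1-(2-bromo-3,5-dimethoxyphenyl)non-8-en-1-one F5. Transfer hydrogenation with RuCl[(R,R)-TsDPEN](p-cymene) in HCO2H/Et3N should then give the (R)-alcohol. The fallback comes back to the route at 7.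

**Further compounds**

F1 | step 13 | (3R)-5,7-dimethoxy-3-{6-[(2S,5S,7S)-7-methyl-1,6-dioxaspiro[4.4]nonan-2-yl]hexyl}-2-benzofuran-1(3H)-one | COc1cc(OC)c2c(c1)[C@@H](CCCCCC[C@H]1CC[C@]3(CC[C@H](C)O3)O1)OC2=O
F2 | step 11 | (3R)-3-{6-[(2S)-5-{(3S)-3-[(tert-butyldimethylsilyl)oxy]butyl}-5-methoxyoxolan-2-yl]hexyl}-5,7-dimethoxy-2-benzofuran-1(3H)-one, both C5 anomers | COc1cc(OC)c2c(c1)[C@@H](CCCCCC[C@H]1CCC(CC[C@H](C)O[Si](C)(C)C(C)(C)C)(OC)O1)OC2=O
F3 | step 11 | (3R)-3-{6-[(2S)-5-[(3S)-3-hydroxybutyl]-5-methoxyoxolan-2-yl]hexyl}-5,7-dimethoxy-2-benzofuran-1(3H)-one, both C5 anomers | COc1cc(OC)c2c(c1)[C@@H](CCCCCC[C@H]1CCC(CC[C@H](C)O)(OC)O1)OC2=O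
F4 | step 3 | racemic 1-(2-bromo-3,5-dimethoxyphenyl)non-8-en-1-ol | COc1cc(OC)c(Br)c(c1)C(CCCCCCC=C)O
F5 | step 3 | 1-(2-bromo-3,5-dimethoxyphenyl)non-8-en-1-one | COc1cc(OC)c(Br)c(c1)C(=O)CCCCCCC=C
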